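**Retrosynthetic overview**

- The strategy rests on one feature of ring C: the ketone carbon C4 lies between C4a of ring A and C3, and C3 is the terminal carbon of the enol ether unit O1–C2(ring B)=C3. C4 can therefore be a formyl carbon on C4a and C3 a vinyl CH2, and the C3–C4 bond is made last by an oxidative aroyl radical cyclisation.
- The 1-arylvinyl ether comes from titanium methylenation of the ring A aryl 3,4,5-trimethoxybenzoate. A free formyl group would not survive that step, so C4 is carried as an aryl bromide and turned into the aldehyde afterwards by Br–Li exchange and DMF.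
- Ring A (five contiguous oxygens) is built from 2,6-dimethoxyphenol: its OH becomes O7, symmetric dibromination followed by two successive Br-to-OH exchanges installs O5 and the O1 oxygen, and the last free ring position takes the bromine that becomes C4.
- Rings A and B are bought as benzenes; ring C is the only ring formed (step 10). BCl3 then frees the 5- and 7-hydroxyls from their isopropyl ethers.

Key step: step 10

Remark: 3,4,5-trimethoxybenzaldehyde and 5-ethynyl-1,2,3-trimethoxybenzene, which appear only in fallbacks, are taken as purchased.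

**Route**

Step 1
Reactants: 1 2,6-dimethoxyphenol; 2 2-bromopropane
Product: 3 2-isopropoxy-1,3-dimethoxybenzene
Conditions: K2CO3, DMSO, 60 °C
Reagents that add atoms: none
Why: Williamson ether synthesis, in which the phenoxide of 1 is alkylated by the secondary bromide in a dipolar aprotic solvent.

Step 2
Reactants: 3 2-isopropoxy-1,3-dimethoxybenzene
Product: 4 1,5-dibromo-3-isopropoxy-2,4-dimethoxybenzene
Conditions: NBS (2.1 equiv), MeCN, 0 °C to rt
Reagents that add atoms: N-bromosuccinimide, O=C1CCC(=O)N1Br
Why: Electrophilic aromatic bromination, in which positions 4 and 6 are each ortho to one in-plane methoxy group and para to the other, while position 5 is only para to the twisted central alkoxy group, so the symmetric 4,6-dibromide should form.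

Step 3
Reactants: 4 1,5-dibromo-3-isopropoxy-2,4-dimethoxybenzene
Product: 7 5-bromo-3-isopropoxy-2,4-dimethoxyphenol, via aryllithium 5 (not isolated), via dimethyl arylboronate 6 (not isolated)
Conditions: n-BuLi (1.0 equiv), THF, −78 °C; B(OMe)3, −78 to 0 °C; then AcOH, 30% H2O2, 0 °C to rt
Reagents that add atoms: n-butyllithium, [Li]CCCC (lithium of intermediate 5 only); trimethyl borate, COB(OC)OC (boron and methoxy groups of intermediate 6 only); hydrogen peroxide, OO (the phenol oxygen)
Why: Bromine–lithium exchange of one of two equivalent bromines (the monolithio arene resists a second exchange), borylation and peroxide oxidation of the arylboronate with aryl migration from boron to oxygen should give the phenol, with no regiochemical question because of the symmetry of 4.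

Step 4
Reactants: 7 5-bromo-3-isopropoxy-2,4-dimethoxyphenol; 2 2-bromopropane
Product: 8 1-bromo-3,5-diisopropoxy-2,4-dimethoxybenzene
Conditions: K2CO3, DMSO, 60 °C
Reagents that add atoms: none
Why: Williamson ether synthesis on a phenol with only one ortho substituent, which fixes the future O5 as its isopropyl ether.

Step 5
Reactants: 8 1-bromo-3,5-diisopropoxy-2,4-dimethoxybenzene
Product: 11 3,5-diisopropoxy-2,4-dimethoxyphenol, via aryllithium 9 (not isolated), via dimethyl arylboronate 10 (not isolated)
Conditions: n-BuLi (1.1 equiv), THF, −78 °C; B(OMe)3, −78 to 0 °C; then AcOH, 30% H2O2, 0 °C to rt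
Reagents that add atoms: n-butyllithium, [Li]CCCC (lithium of intermediate 9 only); trimethyl borate, COB(OC)OC (boron and methoxy groups of intermediate 10 only); hydrogen peroxide, OO (the phenol oxygen)
Why: The same bromine–lithium exchange, borylation and boronate oxidation sequence turns the remaining bromide into the hydroxyl that will become O1, and the acidic oxidation medium limits over-oxidation of the electron-rich phenol.

Step 6
Reactants: 11 3,5-diisopropoxy-2,4-dimethoxyphenol
Product: 12 2-bromo-3,5-diisopropoxy-4,6-dimethoxyphenol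
Conditions: NBS (1.0 equiv), CH2Cl2, −20 to 0 °C
Reagents that add atoms: N-bromosuccinimide, O=C1CCC(=O)N1Br
Why: Electrophilic bromination of a phenol whose only unsubstituted ring position is ortho to the hydroxyl, so the bromine can enter only at the future C4a.

Step 7
Reactants: 12 2-bromo-3,5-diisopropoxy-4,6-dimethoxyphenol; 13 3,4,5-trimethoxybenzoyl chloride
Product: 14 2-bromo-3,5-diisopropoxy-4,6-dimethoxyphenyl 3,4,5-trimethoxybenzoate
Conditions: Et3N, DMAP (cat.), CH2Cl2, 0 °C to rt
Reagents that add atoms: none
Why: O-acylation of a phenol by an acid chloride with nucleophilic catalysis by DMAP, which copes with the two ortho substituents of 12.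

Step 8
Reactants: 14 2-bromo-3,5-diisopropoxy-4,6-dimethoxyphenyl 3,4,5-trimethoxybenzoate
Product: 15 1-bromo-2,4-diisopropoxy-3,5-dimethoxy-6-{[1-(3,4,5-trimethoxyphenyl)ethenyl]oxy}benzene
Conditions: Ti(C5H5)2(CH3)2 (3 equiv), toluene/THF, 65 °C, dark; filtration through basic alumina
Reagents that add atoms: dimethyltitanocene Ti(C5H5)2(CH3)2, C[Ti+2]C.[cH-]1cccc1.[cH-]1cccc1 (delivers CH2)
Why: Petasis methylenation, in which the titanium methylidene formed on heating converts the ester carbonyl into the 1-arylvinyl ether by cycloaddition and cycloreversion, while the aryl bromide and the ethers are inert and the non-acidic work-up protects the enol ether.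

Step 9
Reactants: 15 1-bromo-2,4-diisopropoxy-3,5-dimethoxy-6-{[1-(3,4,5-trimethoxyphenyl)ethenyl]oxy}benzene; 16 N,N-dimethylformamide
Product: 19 2,4-diisopropoxy-3,5-dimethoxy-6-{[1-(3,4,5-trimethoxyphenyl)ethenyl]oxy}benzaldehyde, via aryllithium 17 (not isolated), via lithium hemiaminal alkoxide 18 (not isolated)
Conditions: n-BuLi (1.1 equiv), THF, −78 °C; then DMF (3 equiv), −78 to 0 °C; pH 7 phosphate buffer
Reagents that add atoms: n-butyllithium, [Li]CCCC (lithium of intermediates 17 and 18 only)
Why: Bromine–lithium exchange at −78 °C is faster than any addition to the enol ether, and formylation of the aryllithium with DMF followed by neutral hydrolysis of the hemiaminal alkoxide should give the aldehyde without cleaving the vinyl ether.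

Step 10
Reactants: 19 2,4-diisopropoxy-3,5-dimethoxy-6-{[1-(3,4,5-trimethoxyphenyl)ethenyl]oxy}benzaldehyde
Product: 20 5,7-diisopropoxy-6,8-dimethoxy-2-(3,4,5-trimethoxyphenyl)-4H-chromen-4-one
Conditions: t-BuOOH (5.5 M in decane, 3 equiv), Bu4NI (20 mol%), NaHCO3 (buffer), PhCl (0.05 M), 80 °C
Reagents that add atoms: none
Why: Proposed new method: tert-butoxyl and tert-butylperoxyl radicals generated from t-BuOOH by the iodide/iodine redox cycle abstract the formyl hydrogen of 19, and the aroyl radical on C4a adds to the unsubstituted terminus C3 of the 1-arylvinyl ether, forming C3–C4 and closing ring C in a 6-endo-trig mode to a tertiary C2 radical stabilised by O1 and ring B, which is oxidised to the oxocarbenium ion and loses the C3 proton to give the pyranone. The closest known reaction type is the oxidative acyl radical cyclisation of 2-(allyloxy)benzaldehydes to chroman-4-ones under peroxide conditions, from which this substrate differs in having the alkene one atom closer and as an enol ether. No stereocentre is formed. The selectivity needed is 6-endo attack at C3 over 5-exo attack at C2, and it is secured because C2 is fully substituted and attack there would give an unstabilised primary radical, which could in any case relay to the same C2 radical by a 1,2-acyl shift of the Dowd–Beckwith type. The addition of a nucleophilic aroyl radical to an electron-rich alkene is polarity-mismatched, so the step relies on intramolecularity, on the styrene-like acceptor that gives a benzylic alpha-oxy radical, and on the slow decarbonylation of aroyl radicals. Ring A carries only methyl and isopropyl ethers, whose C–H bonds should be abstracted more slowly than the formyl hydrogen, and the expected competing paths are perester formation at the aroyl radical and attack of iodine or peroxyl species on the enol ether.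

Step 11
Reactants: 20 5,7-diisopropoxy-6,8-dimethoxy-2-(3,4,5-trimethoxyphenyl)-4H-chromen-4-one
Product: 21 5,7-dihydroxy-6,8-dimethoxy-2-(3,4,5-trimethoxyphenyl)-4H-chromen-4-one (5,7-dihydroxy-6,8,3',4',5'-pentamethoxyflavone)
Conditions: BCl3 (1 M in CH2Cl2, 5 equiv), CH2Cl2, −78 to 0 °C; then H2O
Reagents that add atoms: none
Why: Lewis acid dealkylation of aryl ethers, in which BCl3 cleaves the secondary isopropyl ethers through an ionising pathway much faster than the methyl ethers, with the 5-O cleavage assisted by chelation of boron to the C4 carbonyl, so short exposure at low temperature should spare the five methoxy groups.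

**Compound list**

1 | 2,6-dimethoxyphenol | COc1cccc(OC)c1O | starting material
2 | 2-bromopropane | CC(C)Br | starting material
3 | 2-isopropoxy-1,3-dimethoxybenzene | COc1cccc(OC)c1OC(C)C | intermediate
4 | 1,5-dibromo-3-isopropoxy-2,4-dimethoxybenzene | COc1c(Br)cc(Br)c(OC)c1OC(C)C | intermediate
5 | (5-bromo-3-isopropoxy-2,4-dimethoxyphenyl)lithium | [Li]c1cc(Br)c(OC)c(OC(C)C)c1OC | intermediate
6 | dimethyl (5-bromo-3-isopropoxy-2,4-dimethoxyphenyl)boronate | COB(OC)c1cc(Br)c(OC)c(OC(C)C)c1OC | intermediate
7 | 5-bromo-3-isopropoxy-2,4-dimethoxyphenol | COc1c(O)cc(Br)c(OC)c1OC(C)C | intermediate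
8 | 1-bromo-3,5-diisopropoxy-2,4-dimethoxybenzene | COc1c(Br)cc(OC(C)C)c(OC)c1OC(C)C | intermediate
9 | (3,5-diisopropoxy-2,4-dimethoxyphenyl)lithium | [Li]c1cc(OC(C)C)c(OC)c(OC(C)C)c1OC | intermediate
10 | dimethyl (3,5-diisopropoxy-2,4-dimethoxyphenyl)boronate | COB(OC)c1cc(OC(C)C)c(OC)c(OC(C)C)c1OC | intermediate
11 | 3,5-diisopropoxy-2,4-dimethoxyphenol | COc1c(O)cc(OC(C)C)c(OC)c1OC(C)C | intermediate
12 | 2-bromo-3,5-diisopropoxy-4,6-dimethoxyphenol | COc1c(O)c(Br)c(OC(C)C)c(OC)c1OC(C)C | intermediate
13 | 3,4,5-trimethoxybenzoyl chloride | COc1cc(C(Cl)=O)cc(OC)c1OC | starting material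
14 | 2-bromo-3,5-diisopropoxy-4,6-dimethoxyphenyl 3,4,5-trimethoxybenzoate | COc1cc(C(=O)Oc2c(Br)c(OC(C)C)c(OC)c(OC(C)C)c2OC)cc(OC)c1OC | intermediate
15 | 1-bromo-2,4-diisopropoxy-3,5-dimethoxy-6-{[1-(3,4,5-trimethoxyphenyl)ethenyl]oxy}benzene | C=C(Oc1c(Br)c(OC(C)C)c(OC)c(OC(C)C)c1OC)c1cc(OC)c(OC)c(OC)c1 | intermediate
16 | N,N-dimethylformamide | CN(C)C=O | starting material
17 | (2,4-diisopropoxy-3,5-dimethoxy-6-{[1-(3,4,5-trimethoxyphenyl)ethenyl]oxy}phenyl)lithium | [Li]c1c(OC(C)C)c(OC)c(OC(C)C)c(OC)c1OC(=C)c1cc(OC)c(OC)c(OC)c1 | intermediate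
18 | lithium (dimethylamino)(2,4-diisopropoxy-3,5-dimethoxy-6-{[1-(3,4,5-trimethoxyphenyl)ethenyl]oxy}phenyl)methanolate (racemic, transient) | [Li+].[O-]C(N(C)C)c1c(OC(C)C)c(OC)c(OC(C)C)c(OC)c1OC(=C)c1cc(OC)c(OC)c(OC)c1 | intermediate
19 | 2,4-diisopropoxy-3,5-dimethoxy-6-{[1-(3,4,5-trimethoxyphenyl)ethenyl]oxy}benzaldehyde | C=C(Oc1c(OC)c(OC(C)C)c(OC)c(OC(C)C)c1C=O)c1cc(OC)c(OC)c(OC)c1 | intermediate
20 | 5,7-diisopropoxy-6,8-dimethoxy-2-(3,4,5-trimethoxyphenyl)-4H-chromen-4-one | COc1cc(-c2cc(=O)c3c(OC(C)C)c(OC)c(OC(C)C)c(OC)c3o2)cc(OC)c1OC | intermediate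
21 | 5,7-dihydroxy-6,8-dimethoxy-2-(3,4,5-trimethoxyphenyl)-4H-chromen-4-one | COc1cc(-c2cc(=O)c3c(O)c(OC)c(O)c(OC)c3o2)cc(OC)c1OC | target

**Step count and risks**

Total step count: 11. Longest linear sequence: 11 steps (1 to 21).

Steps most likely to fail:

1. Step 10. The aroyl radical may be intercepted by tert-butylperoxyl radicals (perester formation) or oxidised to the acid, the enol ether may be consumed by electrophilic iodine or peroxyl addition, and the polarity-mismatched addition may be too slow to compete. The fallback uses the classical chalcone route; it sets out from phenol 11 and comes back at flavone 20. Friedel–Crafts C-acetylation of 11 at its only free ring position (Ac2O, BF3·OEt2, 60 °C, then aqueous hydrolysis of the boron chelate) should give 1-(2-hydroxy-4,6-diisopropoxy-3,5-dimethoxyphenyl)ethan-1-one F1. Claisen–Schmidt condensation of F1 with 3,4,5-trimethoxybenzaldehyde (KOH, EtOH, rt) should give (E)-1-(2-hydroxy-4,6-diisopropoxy-3,5-dimethoxyphenyl)-3-(3,4,5-trimethoxyphenyl)prop-2-en-1-one F2. Oxidative cyclisation of the 2'-hydroxychalcone (I2 cat., DMSO, 120 °C) should then give 20, which enters step 11.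

2. Step 8. Methylenation may stall at the ester flanked by two ortho substituents, or the 1-arylvinyl ether may be hydrolysed during isolation. The fallback forms the same C–O bond from the alkyne side; it sets out from bromophenol 12 and comes back at 15. Markovnikov hydrophenoxylation of 5-ethynyl-1,2,3-trimethoxybenzene with 12 under monovalent gold catalysis (Ph3PAuCl, AgN(SO2CF3)2, dry toluene, 60 °C) should place the oxygen on the aryl-bearing alkyne carbon. Ring A of 12 has no free C–H, so hydroarylation cannot compete. This fallback makes no new compound (F0).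

3. Step 6. The very electron-rich phenol may be oxidised towards a quinone instead of being brominated on the ring. The fallback drops the bromine and relies on deprotonation; it sets out from 11 and comes back at aryllithium 17. Acylation of 11 with 13 (Et3N, DMAP, CH2Cl2) should give 3,5-diisopropoxy-2,4-dimethoxyphenyl 3,4,5-trimethoxybenzoate F3. Methylenation with Ti(C5H5)2(CH3)2 (toluene/THF, 65 °C) should give 1,3-diisopropoxy-2,4-dimethoxy-5-{[1-(3,4,5-trimethoxyphenyl)ethenyl]oxy}benzene F4. Directed ortho-metalation of F4 at the ring C–H flanked by the two oxygens (n-BuLi, TMEDA, THF, −40 °C) should give 17, which is formylated with 16 as in step 9.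

**Further compounds**

F1 | step 10 | 1-(2-hydroxy-4,6-diisopropoxy-3,5-dimethoxyphenyl)ethan-1-one | CC(=O)c1c(O)c(OC)c(OC(C)C)c(OC)c1OC(C)C
F2 | step 10 | (E)-1-(2-hydroxy-4,6-diisopropoxy-3,5-dimethoxyphenyl)-3-(3,4,5-trimethoxyphenyl)prop-2-en-1-one | COc1cc(/C=C/C(=O)c2c(O)c(OC)c(OC(C)C)c(OC)c2OC(C)C)cc(OC)c1OC
F0 | step 8 | none | none
F3 | step 6 | 3,5-diisopropoxy-2,4-dimethoxyphenyl 3,4,5-trimethoxybenzoate | COc1cc(C(=O)Oc2cc(OC(C)C)c(OC)c(OC(C)C)c2OC)cc(OC)c1OC
F4 | step 6 | 1,3-diisopropoxy-2,4-dimethoxy-5-{[1-(3,4,5-trimethoxyphenyl)ethenyl]oxy}benzene | C=C(Oc1cc(OC(C)C)c(OC)c(OC(C)C)c1OC)c1cc(OC)c(OC)c(OC)c1
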